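Readings and results are calculated for substances that don't exist.

J and X make L.

| flask | J | X | remark | time |
|---|---|---|---|---|
| eta | 0.067 M | 1 equiv | run made earlier |  |
| epsilon | 0.20 M | 1 equiv | run made earlier |  |
| blue | 0.10 M | 1.50 equiv |  | 20 h |
| amber | 0.10 M | 1.00 equiv |  | 20 h |

| run | time / h | L / % | J / % |
|---|---|---|---|
| eta | 1.00 | 2.6 | 97.6 |
| eta | 2.00 | 4.3 | 97.2 |
| eta | 5.00 | 7.6 | 93.0 |
| eta | 12.0 | 14.7 | 87.2 |
| epsilon | 3.00 | 20.2 | 81.9 |
| epsilon | 6.00 | 33.7 | 67.6 |
| epsilon | 10.0 | 44.4 | 58.9 |
| epsilon | 12.0 | 46.4 | 52.3 |

(standard deviation of a reading: 1 percentage point)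
- steps that have been proposed: J + X -> L
- which of these there is most of at the end, counted by the J in it, blue (L / J)
- which of these there is most of at the end, counted by the J in it, amber (L / J)
- final amount of the leader among these, as a percentage of the J charged, in blue
- final amount of the leader among these, as a percentage of the J charged, in amber

I build the flask up one process at a time. First I take the main step alone, second order: the ratio of J reacted to J left, divided by charge and time, should be a constant k. The last L readings give 1.00 × 10⁻⁴ L mol⁻¹ s⁻¹ in epsilon but 5.95 × 10⁻⁵ L mol⁻¹ s⁻¹ in eta, so amber would keep 58.1% or 70.0% of its J.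

Next I add what that shift shows: k grows with concentration to the power 0.476, as read from these readings. I round this to 0.5, so the total order is 2.50. Integrating that law, with rate constant κ, on epsilon's last L reading gives a clock θ, which is 1/κ divided by the epsilon charge to the power 1.50, of 11.6 h, and on that clock amber keeps 64.9% of its J.

Last comes the excess. J is blue's limiting reagent, and the balance says X falls as J falls. Equimolar runs cannot show how the order divides between J and X. I commit, as a bet the readings don't prove, to first order in J and 1.50 in X. My rule is ln(2)/(κX^1.50), with X the mean concentration of X while half the J goes. In blue that mean is 0.125 M, so τ, the half-life of J at the mean X, is 16.3 h, shorter than the run, and J ends near 42.7%. With the split reversed, J would end near 52.5%.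

The forecast gives J at 53% in blue and J at 65% in amber, calling blue "this is a close call". On blue's leader I differ from it.

Blue ends with L leading at 54.1%, and amber with J at 64.7%.

    J + X → L, rate k1*[J]*[X]^1.5 (k = 2.70 × 10⁻⁴ L¹·⁵ mol⁻¹·⁵ s⁻¹)

In blue, τ of 16.3 h stands below the 20 h run, and more than half the J is L. In amber, J's half-life by this step at 7.34 h is 30 h, longer than the run, and J still leads.

Now take a neighbour of amber charged with 0.250 equiv of X, where X is the limiting reagent and L can reach 25.0% of the J charged. On the charged X, τ is 182 h, so 7.32% of the J reacts; on the mean X that becomes 5.82%. The flask gives L at 6.05%.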